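The saturated, unbranched C28 acyl chain is cut at its C8–C9 bond (numbered from the ester carbonyl, C1). This is an unactivated CH2–CH2 bond between two primary carbons, insulated from the carbonyl by six methylenes (C2–C7). The key step forges this sp3–sp3 bond in one copper-catalysed cross-coupling of icosylmagnesium bromide 5 with 2-phenylethyl 8-bromooctanoate 3. The complete C36 wax ester should emerge directly, with the phenyl ring and the O–CH2–CH2 ester linkage carried through as spectators. The precursor 3 is the ω-bromo C8 ester, made by esterifying 8-bromooctanoic acid 1 with 2-phenylethanol 2; the C20 partner comes from 1-bromoicosane 4.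

Key step: step 2

Remark: "phenylethyl" is read as 2-phenylethyl, as the SMILES shows. The target has no stereocentre and no ring other than the phenyl ring, so no step needs stereocontrol. Compounds 1, 2 and 4 are taken as commercially available.

Step 1
Reactants: 1 8-bromooctanoic acid; 2 2-phenylethanol
Product: 3 2-phenylethyl 8-bromooctanoate
Conditions: TsOH·H2O (5 mol%), toluene, reflux, Dean–Stark trap
Reagents that add atoms: none
Why: Fischer esterification of an unhindered acid with a primary alcohol, driven to completion by azeotropic removal of water; the primary C–Br bond should be inert to TsOH in toluene.

Step 2
Reactants: 4 1-bromoicosane; 3 2-phenylethyl 8-bromooctanoate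
Product: 6 2-phenylethyl octacosanoate, via icosylmagnesium bromide 5 (not isolated)
Conditions: 4, Mg turnings (I2 activation), THF, 45 °C; the warm solution of 5 (1.2 equiv) then added slowly to 3, Li2CuCl4 (3 mol%), NMP (4 equiv), THF, 0 → 20 °C; aq. NH4Cl
Reagents that add atoms: none
Why: Kochi–Cahiez copper-catalysed sp3–sp3 cross-coupling (Kumada-type): magnesium insertion into 4 gives 5, which transmetallates to the copper(I) species formed from Li2CuCl4, and the resulting icosylcuprate should displace the primary bromide of 3 by SN2-type oxidative addition and reductive elimination, forging the C8–C9 bond of the C28 chain. The closest known reaction type is the Li2CuCl4/NMP-catalysed coupling of primary alkyl Grignard reagents with ω-bromoalkanoate esters. No ring is closed and no stereocentre is formed. The step needs chemoselectivity for the C–Br bond over the ester C=O of 3 and cross- over homo-coupling; the unhindered primary bromide, the NMP-accelerated copper cycle that outruns uncatalysed carbonyl addition at 0–20 °C, and the slow addition that keeps the concentration of free 5 low should secure both. The six methylenes between C8 and the carbonyl rule out chelation-directed or enolate-mediated side reactions at the reacting carbon.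

Compound list
1 | 8-bromooctanoic acid | OC(=O)CCCCCCCBr | starting material
2 | 2-phenylethanol | OCCc1ccccc1 | starting material
3 | 2-phenylethyl 8-bromooctanoate | BrCCCCCCCC(=O)OCCc1ccccc1 | intermediate
4 | 1-bromoicosane | CCCCCCCCCCCCCCCCCCCCBr | starting material
5 | icosylmagnesium bromide | CCCCCCCCCCCCCCCCCCCC[Mg]Br | intermediate (not isolated)
6 | 2-phenylethyl octacosanoate | CCCCCCCCCCCCCCCCCCCCCCCCCCCC(=O)OCCc1ccccc1 | target

Total step count: 2
Longest linear sequence: 2 steps (1 → 3 → 6)

Steps most likely to fail (the route has only two steps, so both are ranked):

Step 2. The Grignard reagent may add to the ester carbonyl faster than the copper cycle consumes it. Wurtz-type homocoupling may also occur during magnesium insertion or coupling, and the long-chain organomagnesium may precipitate at low temperature and stall the reaction. The fallback reverses the polarity so that the ester sits on a carbonyl-inert organozinc nucleophile; it sets out from 3 and 4 and comes back to the route at 6. Compound 3 would be treated with activated zinc dust and LiCl in THF at 50 °C to give [8-oxo-8-(2-phenylethoxy)octyl]zinc bromide F1. This would then be joined to 4 in a palladium-catalysed alkyl–alkyl Negishi coupling (Pd-PEPPSI-IPr 2 mol%, LiBr, THF/NMP, 20 °C), which should give 6 directly.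

Step 1. The equilibrium esterification may stop short of full conversion, or the hot acid may divert 2 into ether formation or dehydration. The fallback replaces the equilibrium by an irreversible acylation; it sets out from 1 and comes back to the route at 3. Compound 1 would be converted with oxalyl chloride and catalytic DMF in CH2Cl2 into 8-bromooctanoyl chloride F2, which would be treated with 2 and pyridine in CH2Cl2 at 0 °C to give 3.

Further compounds
F1 | step 2 | [8-oxo-8-(2-phenylethoxy)octyl]zinc bromide | Br[Zn]CCCCCCCC(=O)OCCc1ccccc1
F2 | step 1 | 8-bromooctanoyl chloride | ClC(=O)CCCCCCCBr
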